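**Retrosynthetic overview**
1. Enone Cα=Cβ: Claisen–Schmidt disconnection to a 7-acetyl-2,3-dihydrobenzofuran and 4-hydroxybenzaldehyde. Ring B is bought intact and joined last.
2. Dihydrofuran O1–C2 bond and the only stereocentre: 5-exo-tet opening, with inversion, of an (R)-prenyl epoxide by the acetyl-chelated 2-OH. The epoxide comes from chiral-dioxirane organocatalysis on the prenyl alkene, in the same flask.
3. The 4-OH para to the acetyl group is silylated first, so only the ortho-acyl phenol can close the ring.
4. Aryl C3–CH2 bond: phenoxide C-prenylation of 2',4'-dihydroxy-6'-methoxyacetophenone with prenyl bromide.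
5. Ring order: ring A is bought, the dihydrofuran ring is the only ring made (step 3), and ring B is attached in step 4.

Assumption: the stereocentre read from the SMILES is (S). The D-fructose-derived Shi ketone (1,2:4,5-di-O-isopropylidene-β-D-erythro-2,3-hexodiulo-2,6-pyranose, CC1(C)OC[C@@]2(O1)OC[C@H]3OC(C)(C)O[C@H]3C2=O) is bought and used only as catalyst.

**Step 1**
Reactants: 1 2',4'-dihydroxy-6'-methoxyacetophenone; 2 prenyl bromide (1-bromo-3-methylbut-2-ene)
Product: 3 1-[2,4-dihydroxy-6-methoxy-3-(3-methylbut-2-en-1-yl)phenyl]ethan-1-one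
Conditions: KOH (2 equiv), H2O, 0 °C; 2 (1.1 equiv) dropwise, 0 → 23 °C, 4 h; then 1 M HCl
Reagents that add atoms: none
Why: Phenoxide C-alkylation (nuclear prenylation): in water the phenoxide oxygens are hydrogen-bonded and shielded, so the soft allylic bromide is taken by ring carbon, and C3, ortho to both O− groups and less crowded than C5 beside OMe, is the most nucleophilic site (moderate yield, isomers removed by chromatography).

**Step 2**
Reactants: 3 1-[2,4-dihydroxy-6-methoxy-3-(3-methylbut-2-en-1-yl)phenyl]ethan-1-one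
Product: 4 1-[2-hydroxy-6-methoxy-3-(3-methylbut-2-en-1-yl)-4-(triisopropylsilyloxy)phenyl]ethan-1-one
Conditions: TIPSCl (1.1 equiv), imidazole (2.5 equiv), DMF, 0 → 23 °C
Reagents that add atoms: chlorotriisopropylsilane (TIPSCl), CC(C)[Si](Cl)(C(C)C)C(C)C
Why: Chemoselective phenol silylation: the 2-OH is locked in a hydrogen bond to the acetyl C=O and flanked on both sides, so only the free, more acidic 4-OH reacts, which removes the competing nucleophile for the ring closure of step 3.

**Step 3**
Reactants: 4 1-[2-hydroxy-6-methoxy-3-(3-methylbut-2-en-1-yl)-4-(triisopropylsilyloxy)phenyl]ethan-1-one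
Product: 6 1-[(2S)-2-(2-hydroxypropan-2-yl)-6-methoxy-4-(triisopropylsilyloxy)-2,3-dihydro-1-benzofuran-7-yl]ethan-1-one, via (R)-epoxide 5 (not isolated)
Conditions: D-fructose-derived Shi ketone (30 mol %), 2KHSO5·KHSO4·K2SO4 (1.4 equiv), K2CO3 (5.8 equiv), Bu4NHSO4 (5 mol %), MeCN–CH2(OMe)2 (1:2)/aq Na2B4O7–Na2H2EDTA buffer (pH 10.5), 0 °C, 2 h; then 23 °C, 3 h
Reagents that add atoms: potassium peroxymonosulfate (KHSO5, one O atom passed on through the catalyst dioxirane), [K+].[O-]S(=O)(=O)OO
Why: Proposed new method: a chiral-dioxirane epoxidation/5-exo-tet etherification cascade run directly on a free, carbonyl-chelated ortho-prenylphenol (an acylphloroglucinol), a substrate class not yet shown because such phenols are normally masked; KHSO5 converts the ketone into its dioxirane, which transfers oxygen through the usual spiro transition state (olefinic H beside the spiroketal) to give the (R)-epoxide 5 as for other RCH2CH=CMe2 alkenes (about 90% ee expected), the electron-rich alkene reacting faster than the ring because the acetyl group and the O–H···O=C bond lower the ring electron density and keep the phenol largely un-ionised at 0 °C, and on warming the carbonate buffer ionises the 2-OH, whose phenoxide attacks the less hindered secondary epoxide carbon from the back (Baldwin-favoured 5-exo-tet, SN2 inversion, R to S) while the 4-O-TIPS oxygen cannot compete, so ring and stereocentre are set in one flask; closest known reaction type: Shi asymmetric epoxidation of O-protected ortho-prenylphenols followed by a separate deprotection and base-induced cyclisation.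

**Step 4**
Reactants: 6 1-[(2S)-2-(2-hydroxypropan-2-yl)-6-methoxy-4-(triisopropylsilyloxy)-2,3-dihydro-1-benzofuran-7-yl]ethan-1-one; 7 4-hydroxybenzaldehyde
Product: 10 (E)-1-[(2S)-4-hydroxy-2-(2-hydroxypropan-2-yl)-6-methoxy-2,3-dihydro-1-benzofuran-7-yl]-3-(4-hydroxyphenyl)prop-2-en-1-one (target), via free phenol ketone 8 (not isolated), via aldol adduct 9 (not isolated)
Conditions: 7 (3 equiv), KOH (20 equiv, 50% aq), EtOH, N2, 23 → 50 °C, 24–48 h; then 1 M HCl to pH 4; recrystallise
Reagents that add atoms: none
Why: Claisen–Schmidt condensation (aldol addition then E1cB dehydration): hydroxide first cleaves the activated aryl silyl ether, the methyl ketone enolate (acetyl twisted out of the ring plane by its two ortho ethers, so little deactivated by the para phenoxide) adds to 7 and loss of water gives the conjugated E-enone, while the lack of a free ortho OH rules out flavanone formation and the C2 stereocentre, which carries no acidic hydrogen, is untouched.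

**Compound list**
1 | 1-(2,4-dihydroxy-6-methoxyphenyl)ethan-1-one (2',4'-dihydroxy-6'-methoxyacetophenone) | CC(=O)c1c(O)cc(O)cc1OC | starting material
2 | 1-bromo-3-methylbut-2-ene (prenyl bromide) | CC(C)=CCBr | starting material
3 | 1-[2,4-dihydroxy-6-methoxy-3-(3-methylbut-2-en-1-yl)phenyl]ethan-1-one | CC(=O)c1c(O)c(CC=C(C)C)c(O)cc1OC | intermediate
4 | 1-[2-hydroxy-6-methoxy-3-(3-methylbut-2-en-1-yl)-4-(triisopropylsilyloxy)phenyl]ethan-1-one | CC(=O)c1c(O)c(CC=C(C)C)c(O[Si](C(C)C)(C(C)C)C(C)C)cc1OC | intermediate
5 | 1-[3-{[(2R)-3,3-dimethyloxiran-2-yl]methyl}-2-hydroxy-6-methoxy-4-(triisopropylsilyloxy)phenyl]ethan-1-one | CC(=O)c1c(O)c(C[C@H]2OC2(C)C)c(O[Si](C(C)C)(C(C)C)C(C)C)cc1OC | intermediate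
6 | 1-[(2S)-2-(2-hydroxypropan-2-yl)-6-methoxy-4-(triisopropylsilyloxy)-2,3-dihydro-1-benzofuran-7-yl]ethan-1-one | COc1cc(O[Si](C(C)C)(C(C)C)C(C)C)c2c(c1C(C)=O)O[C@H](C(C)(C)O)C2 | intermediate
7 | 4-hydroxybenzaldehyde | O=Cc1ccc(O)cc1 | starting material
8 | 1-[(2S)-4-hydroxy-2-(2-hydroxypropan-2-yl)-6-methoxy-2,3-dihydro-1-benzofuran-7-yl]ethan-1-one | COc1cc(O)c2c(c1C(C)=O)O[C@H](C(C)(C)O)C2 | intermediate
9 | 3-hydroxy-1-[(2S)-4-hydroxy-2-(2-hydroxypropan-2-yl)-6-methoxy-2,3-dihydro-1-benzofuran-7-yl]-3-(4-hydroxyphenyl)propan-1-one (both carbinol epimers) | COc1cc(O)c2c(c1C(=O)CC(O)c1ccc(O)cc1)O[C@H](C(C)(C)O)C2 | intermediate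
10 | (E)-1-[(2S)-4-hydroxy-2-(2-hydroxypropan-2-yl)-6-methoxy-2,3-dihydro-1-benzofuran-7-yl]-3-(4-hydroxyphenyl)prop-2-en-1-one | COc1cc(O)c2c(c1C(=O)/C=C/c1ccc(O)cc1)O[C@H](C(C)(C)O)C2 | target

Total step count: 4. Longest linear sequence: 4.

**Three steps most likely to fail**

Step 3 (the new cascade). The risks are these:
- The free phenol or its phenoxide may be oxidised by the dioxirane or by KHSO5.
- The silyl ether may be lost before ring closure.
- The closure may stall.
- The ee may fall below about 90%.

The fallback uses known chemistry, keeps the same organocatalyst, sets out from 4 and comes back at 6. The chelated phenol of 4 is acetylated (Ac2O, Et3N, DMAP, CH2Cl2) to the aryl acetate F2. The standard Shi epoxidation of this fully masked prenylarene, under the same ketone/KHSO5/K2CO3 conditions at 0 °C, gives the isolated (R)-epoxy acetate F3. Brief K2CO3/MeOH at 0 °C removes the acetate, and the freed phenoxide closes 5-exo with inversion to 6.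

Step 1. The risk is a mixture of C3-, C5-, O- and bis-prenylated products with a low isolated yield of 3. The fallback sets out from 1 and comes back at 3. The more acidic 4-OH of 1 is etherified with tert-butyl 2-methylbut-3-en-2-yl carbonate and Pd(PPh3)4 (THF, 0 °C) to the 1,1-dimethylallyl aryl ether F1. Heating F1 (N,N-diethylaniline, 130 °C) triggers the aromatic Claisen [3,3] rearrangement. This places a linear prenyl group at C3, because the chelate ring of the 2-hydroxyacetophenone gives the C3–C4 bond more double-bond character, as in the classical 4-allyloxy-2-hydroxyacetophenone case.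

Step 4. The risk is a sluggish, low-yielding condensation, because both partners are phenoxides and the aldehyde phenoxide is a poor electrophile. The fallback sets out from 6 and comes back at 10. Ketone 6 is condensed (KOH, EtOH–H2O, 23 °C, silyl ether lost in the same pot) with commercial 4-(methoxymethoxy)benzaldehyde, whose carbonyl group is not deactivated. This gives the mono-MOM chalcone F4. Dilute HCl in MeOH (40 °C) then removes the acetal and gives 10.

**Further compounds**
F1 | step 1 | 1-{2-hydroxy-6-methoxy-4-[(2-methylbut-3-en-2-yl)oxy]phenyl}ethan-1-one | CC(=O)c1c(O)cc(OC(C)(C)C=C)cc1OC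
F2 | step 3 | 2-acetyl-3-methoxy-6-(3-methylbut-2-en-1-yl)-5-(triisopropylsilyloxy)phenyl acetate | CC(=O)Oc1c(CC=C(C)C)c(O[Si](C(C)C)(C(C)C)C(C)C)cc(OC)c1C(C)=O
F3 | step 3 | 2-acetyl-6-{[(2R)-3,3-dimethyloxiran-2-yl]methyl}-3-methoxy-5-(triisopropylsilyloxy)phenyl acetate | CC(=O)Oc1c(C[C@H]2OC2(C)C)c(O[Si](C(C)C)(C(C)C)C(C)C)cc(OC)c1C(C)=O
F4 | step 4 | (E)-1-[(2S)-4-hydroxy-2-(2-hydroxypropan-2-yl)-6-methoxy-2,3-dihydro-1-benzofuran-7-yl]-3-[4-(methoxymethoxy)phenyl]prop-2-en-1-one | COCOc1ccc(/C=C/C(=O)c2c(OC)cc(O)c3c2O[C@H](C(C)(C)O)C3)cc1
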